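**Plan**

1. Cuts: once the benzyl-type protecting groups are removed, both C4–C4a aryl ketone bonds are cut in one move. This opens the two rings C to a C2-symmetric bis(3-aryl-3-aryloxypropanoic acid). The two O1–C2 ether bonds are cut next (biphenol plus two benzylic alcohols), and the C6–C6'' biaryl bond last.
2. Enabling feature: in each phloroglucinol-type ring A, C4a lies between C8a (bearing O1) and oxygenated C5, and para to oxygenated C7, so it is a highly nucleophilic arene carbon. C6, para to O1, is blocked by the biaryl bond, and the two carbons ortho to O1 are equivalent. An acylium ion tethered through O1–C2–C3 can therefore close ring C only at C4a.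
3. Forward order: the ring A–ring A biaryl is built first from 5-bromoresorcinol (iodination between the hydroxyls, benzylation, Ullmann coupling, Br to OH). Two ring B units are attached by a double Mitsunobu etherification, the vinyl groups are cut down to carboxylic acids, both rings C close in one operation, and one hydrogenolysis frees all six phenols.
4. Stereochemistry: C2 and C2'' come from one catalytic enantioselective allylboration of protected 4-hydroxybenzaldehyde (R alcohol). They are inverted to S in the Mitsunobu step and not touched afterwards.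
5. Design points: C4 travels as a vinyl carbon, because a β-hydroxy ester would dehydrate to the cinnamate on Mitsunobu activation. The ring B phenol is carried as a benzyl carbonate, which is electron-poor enough to hold back a C2 cation yet removable without base.

Key step: step 10

Remark: the target SMILES fixes only C2 and C2''. The C6–C6'' axis becomes stereogenic once both rings C are closed and is taken as unspecified, so atropisomers of 16 and 18 are carried together.

**Route**

Step 1
Reactants: 1 5-bromoresorcinol (5-bromobenzene-1,3-diol)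
Product: 2 5-bromo-2-iodobenzene-1,3-diol
Conditions: I2 (1.05 equiv), NaHCO3, H2O/THF, 0 °C to rt
Reagents that add atoms: iodine, [I][I]
Why: Electrophilic aromatic iodination of a resorcinol under aqueous bicarbonate goes to the carbon between the two hydroxyl groups, as in the standard preparation of 2-iodoresorcinol, and the bromine at C5 additionally shields C4 and C6, so the halogen that becomes the biaryl bond is placed para to the future O1 without ambiguity.

Step 2
Reactants: 2 5-bromo-2-iodobenzene-1,3-diol
Product: 3 1,3-bis(benzyloxy)-5-bromo-2-iodobenzene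
Conditions: BnBr, K2CO3, DMF, rt
Reagents that add atoms: benzyl bromide, BrCc1ccccc1
Why: Williamson ether synthesis on both phenols gives benzyl ethers that keep ring A electron-rich for the later acylation and leave by hydrogenolysis at the end, and neither aryl halide reacts with K2CO3 at room temperature.

Step 3
Reactants: 3 1,3-bis(benzyloxy)-5-bromo-2-iodobenzene (two molecules)
Product: 4 2,2',6,6'-tetrakis(benzyloxy)-4,4'-dibromo-1,1'-biphenyl
Conditions: activated Cu powder, DMF, 130 °C, argon
Reagents that add atoms: none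
Why: Ullmann reductive homocoupling, the classical entry to tetra-ortho-alkoxy biaryls from 2-iodoresorcinol diethers, takes place at the C–I bond, which is flanked by two coordinating ether oxygens and reacts with copper far faster than the unactivated C–Br bond, so both bromines should be kept.

Step 4
Reactants: 4 2,2',6,6'-tetrakis(benzyloxy)-4,4'-dibromo-1,1'-biphenyl
Product: 5 2,2',6,6'-tetrakis(benzyloxy)-[1,1'-biphenyl]-4,4'-diol
Conditions: Pd2(dba)3 (cat.), t-BuXPhos [2-di-tert-butylphosphino-2',4',6'-triisopropylbiphenyl], KOH, 1,4-dioxane/H2O, 100 °C, argon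
Reagents that add atoms: potassium hydroxide, [K+].[OH-]
Why: Palladium-catalysed hydroxylation of aryl bromides with KOH (Buchwald–Hartwig-type C–O coupling with a bulky biarylphosphine) suits unhindered positions such as C4 and C4', excess hydroxide in aqueous dioxane holds back diaryl ether formation, and benzyl ethers are inert.

Step 5
Reactants: 6 4-hydroxybenzaldehyde
Product: 7 benzyl 4-formylphenyl carbonate
Conditions: CbzCl, Et3N, CH2Cl2, 0 °C
Reagents that add atoms: benzyl chloroformate, O=C(Cl)OCc1ccccc1
Why: O-acylation of the phenol with a chloroformate (carbonate formation) gives an electron-poor oxygen substituent on ring B that disfavours a benzylic cation at the future C2 and leaves under the same neutral hydrogenolysis as the benzyl ethers.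

Step 6
Reactants: 7 benzyl 4-formylphenyl carbonate; 8 allylboronic acid pinacol ester
Product: 10 benzyl 4-[(1R)-1-hydroxybut-3-en-1-yl]phenyl carbonate, via homoallyl pinacol borate 9 (not isolated)
Conditions: (R)-TRIP [(R)-3,3'-bis(2,4,6-triisopropylphenyl)-1,1'-binaphthyl-2,2'-diyl hydrogen phosphate] (5 mol %), toluene, −30 °C; aqueous work-up
Reagents that add atoms: none
Why: Chiral-phosphoric-acid-catalysed asymmetric allylboration of an aromatic aldehyde runs through a closed six-membered chair transition state in which the (R)-catalyst binds a boronate oxygen and the formyl hydrogen and directs allyl transfer to the Re face, which sets the carbinol centre as R, while the neutral medium leaves the carbonate intact.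

Step 7
Reactants: 5 2,2',6,6'-tetrakis(benzyloxy)-[1,1'-biphenyl]-4,4'-diol; 10 benzyl 4-[(1R)-1-hydroxybut-3-en-1-yl]phenyl carbonate (two molecules, 2.4 equiv used)
Product: 11 2,2',6,6'-tetrakis(benzyloxy)-4,4'-bis{[(1S)-1-(4-{[(benzyloxy)carbonyl]oxy}phenyl)but-3-en-1-yl]oxy}-1,1'-biphenyl
Conditions: PPh3, DIAD, toluene, 0 °C to rt
Reagents that add atoms: none
Why: In this two-fold Mitsunobu etherification each alkoxyphosphonium ion is displaced by the phenoxide in an SN2 reaction with inversion (R to S), the electron-poor ring B and the non-polar solvent hold back ionisation, a homoallylic alcohol is far less prone to dehydration than a β-hydroxy ester, and any minor enantiomer of 10 should end up mainly in the separable (R,S) diastereomer.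

Step 8
Reactants: 11 the (S,S)-bis(homoallyl aryl ether)
Product: 13 2,2',6,6'-tetrakis(benzyloxy)-4,4'-bis{[(1S)-1-(4-{[(benzyloxy)carbonyl]oxy}phenyl)-3-oxopropyl]oxy}-1,1'-biphenyl, via bis(1,2-diol) 12 (not isolated)
Conditions: OsO4 (cat.), NaIO4, 2,6-lutidine, 1,4-dioxane/H2O, rt; extractive work-up, used crude
Reagents that add atoms: osmium tetroxide (catalytic carrier of the oxygen), O=[Os](=O)(=O)=O; sodium periodate (terminal oxygen source), [Na+].[O-]I(=O)(=O)=O
Why: In the Lemieux–Johnson oxidation, catalytic osmylation attacks only the two terminal alkenes and periodate cleaves the resulting diols 12, while arenes, benzyl ethers and carbonates are inert and the nearly neutral lutidine-buffered medium should keep the β-aryloxy aldehyde from E1cB loss of the phenol.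

Step 9
Reactants: 13 the (S,S)-bis(aldehyde)
Product: 14 (3S,3'S)-3,3'-{[2,2',6,6'-tetrakis(benzyloxy)-[1,1'-biphenyl]-4,4'-diyl]bis(oxy)}bis[3-(4-{[(benzyloxy)carbonyl]oxy}phenyl)propanoic acid]
Conditions: NaClO2, NaH2PO4, 2-methyl-2-butene (large excess), t-BuOH/THF/H2O, 0 °C to rt
Reagents that add atoms: sodium chlorite, [Na+].[O-]Cl=O
Why: The Pinnick oxidation converts the aldehydes into acids at about pH 4 without enolisation-driven elimination or epimerisation, and the excess 2-methyl-2-butene takes up the hypochlorous acid before it can chlorinate ring A.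

Step 10
Reactants: 14 the (3S,3'S)-bis(3-aryl-3-aryloxypropanoic acid)
Product: 16 (2S,2''S)-5,5'',7,7''-tetra-O-benzyl-4',4'''-bis-O-(benzyloxycarbonyl)succedaneaflavanone [(2S,2'S)-5,5',7,7'-tetrakis(benzyloxy)-2,2'-bis(4-{[(benzyloxy)carbonyl]oxy}phenyl)-[6,6'-bichromane]-4,4'-dione], via bis(trifluoroacetic mixed anhydride) 15 (not isolated)
Conditions: (CF3CO)2O (2.4 equiv), CH2Cl2 (dilute), 0 °C to rt
Reagents that add atoms: trifluoroacetic anhydride, O=C(OC(=O)C(F)(F)F)C(F)(F)F (its atoms are held only in intermediate 15 and are lost again in 16)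
Why: Each carboxylic acid is turned into the mixed trifluoroacetic anhydride 15, which reacts as an acylium ion with the ring A carbon ortho to the ether oxygen, and loss of the proton from the arenium ion gives the C4–C4a aryl ketone; this is an intramolecular Friedel–Crafts acylation, the classical route from 3-aryloxypropanoic acids to chroman-4-ones, run here at both ends of the molecule. Both rings C close as six-membered rings in a 6-exo mode with respect to the acyl C=O, with the C4a–C8a bond of ring A as the endocyclic π-nucleophile. No stereocentre is made, since C2 and C2'' are carried in from 14 and take no part in the bond formation, while the biaryl axis becomes stereogenic on the second closure and is left uncontrolled in line with the remark above. Regioselectivity is secured by the substrate, because the two positions ortho to each ether oxygen are equivalent and the para position is taken by the biaryl bond, so only the 6,6''-linked isomer can arise. Chemoselectivity rests on the trioxygenated ring A being acylated without any Lewis acid, which spares the benzyl ethers (also the one peri to the new ketone) and the carbonates, and on the small excess of anhydride, which keeps intermolecular trifluoroacetylation at C8 behind the intramolecular closure. Configurational integrity needs the C2–O1 bond not to ionise, and here the 4'-carbonate and the β-acyl group both destabilise the benzylic cation while dilute trifluoroacetic acid is the only acid present.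

Step 11
Reactants: 16 the protected (2S,2''S)-biflavanone
Product: 18 succedaneaflavanone [(2S,2'S)-5,5',7,7'-tetrahydroxy-2,2'-bis(4-hydroxyphenyl)-[6,6'-bichromane]-4,4'-dione], via bis(aryl hydrogen carbonate) 17 (not isolated)
Conditions: H2 (1 atm), 10% Pd/C, EtOAc/MeOH, rt
Reagents that add atoms: none
Why: Catalytic hydrogenolysis cleaves the six primary benzylic C–O bonds (four ethers and two carbonates, the latter giving 17, which loses CO2) faster than the secondary ring-bound C2–O1 bond, as is usual for benzylated flavanones, and the neutral medium avoids the base-induced opening to the chalcone that would racemise C2 and C2''.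

**Compound list**

1 | 5-bromoresorcinol | Oc1cc(O)cc(Br)c1 | starting material
2 | 5-bromo-2-iodobenzene-1,3-diol | Oc1cc(Br)cc(O)c1I | intermediate
3 | 1,3-bis(benzyloxy)-5-bromo-2-iodobenzene | Brc1cc(OCc2ccccc2)c(I)c(OCc2ccccc2)c1 | intermediate
4 | 2,2',6,6'-tetrakis(benzyloxy)-4,4'-dibromo-1,1'-biphenyl | Brc1cc(OCc2ccccc2)c(-c2c(OCc3ccccc3)cc(Br)cc2OCc2ccccc2)c(OCc2ccccc2)c1 | intermediate
5 | 2,2',6,6'-tetrakis(benzyloxy)-[1,1'-biphenyl]-4,4'-diol | Oc1cc(OCc2ccccc2)c(-c2c(OCc3ccccc3)cc(O)cc2OCc2ccccc2)c(OCc2ccccc2)c1 | intermediate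
6 | 4-hydroxybenzaldehyde | O=Cc1ccc(O)cc1 | starting material
7 | benzyl 4-formylphenyl carbonate | O=Cc1ccc(OC(=O)OCc2ccccc2)cc1 | intermediate
8 | allylboronic acid pinacol ester | C=CCB1OC(C)(C)C(C)(C)O1 | starting material
9 | (R)-homoallyl pinacol borate, the O-Bpin derivative of 10 (not isolated) | C=CC[C@@H](OB1OC(C)(C)C(C)(C)O1)c1ccc(OC(=O)OCc2ccccc2)cc1 | intermediate
10 | benzyl 4-[(1R)-1-hydroxybut-3-en-1-yl]phenyl carbonate | C=CC[C@@H](O)c1ccc(OC(=O)OCc2ccccc2)cc1 | intermediate
11 | (S,S)-bis(homoallyl aryl ether) of 5 | C=CC[C@@H](c1ccc(OC(=O)OCc2ccccc2)cc1)Oc1cc(OCc2ccccc2)c(-c2c(OCc3ccccc3)cc(O[C@@H](CC=C)c3ccc(OC(=O)OCc4ccccc4)cc3)cc2OCc2ccccc2)c(OCc2ccccc2)c1 | intermediate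
12 | (S,S)-bis(1,2-diol) from 11, new carbinol centres as a mixture (not isolated) | OCC(O)C[C@@H](c1ccc(OC(=O)OCc2ccccc2)cc1)Oc1cc(OCc2ccccc2)c(-c2c(OCc3ccccc3)cc(O[C@@H](CC(O)CO)c3ccc(OC(=O)OCc4ccccc4)cc3)cc2OCc2ccccc2)c(OCc2ccccc2)c1 | intermediate
13 | (S,S)-bis(3-aryl-3-aryloxypropanal) | O=CC[C@@H](c1ccc(OC(=O)OCc2ccccc2)cc1)Oc1cc(OCc2ccccc2)c(-c2c(OCc3ccccc3)cc(O[C@@H](CC=O)c3ccc(OC(=O)OCc4ccccc4)cc3)cc2OCc2ccccc2)c(OCc2ccccc2)c1 | intermediate
14 | (3S,3'S)-bis(3-aryl-3-aryloxypropanoic acid), precursor of the key step | OC(=O)C[C@@H](c1ccc(OC(=O)OCc2ccccc2)cc1)Oc1cc(OCc2ccccc2)c(-c2c(OCc3ccccc3)cc(O[C@@H](CC(=O)O)c3ccc(OC(=O)OCc4ccccc4)cc3)cc2OCc2ccccc2)c(OCc2ccccc2)c1 | intermediate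
15 | bis(trifluoroacetic mixed anhydride) of 14 (not isolated) | FC(F)(F)C(=O)OC(=O)C[C@@H](c1ccc(OC(=O)OCc2ccccc2)cc1)Oc1cc(OCc2ccccc2)c(-c2c(OCc3ccccc3)cc(O[C@@H](CC(=O)OC(=O)C(F)(F)F)c3ccc(OC(=O)OCc4ccccc4)cc3)cc2OCc2ccccc2)c(OCc2ccccc2)c1 | intermediate
16 | (2S,2''S)-5,5'',7,7''-tetra-O-benzyl-4',4'''-bis-O-(benzyloxycarbonyl)succedaneaflavanone, product of the key step | O=C1C[C@@H](c2ccc(OC(=O)OCc3ccccc3)cc2)Oc2cc(OCc3ccccc3)c(-c3c(OCc4ccccc4)cc4c(c3OCc3ccccc3)C(=O)C[C@@H](c3ccc(OC(=O)OCc5ccccc5)cc3)O4)c(OCc3ccccc3)c21 | intermediate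
17 | (2S,2''S)-succedaneaflavanone 4',4'''-bis(hydrogen carbonate) (not isolated) | O=C1C[C@@H](c2ccc(OC(=O)O)cc2)Oc2cc(O)c(-c3c(O)cc4c(c3O)C(=O)C[C@@H](c3ccc(OC(=O)O)cc3)O4)c(O)c21 | intermediate
18 | succedaneaflavanone, (2S,2''S) | O=C1C[C@@H](c2ccc(O)cc2)Oc2cc(O)c(-c3c(O)cc4c(c3O)C(=O)C[C@@H](c3ccc(O)cc3)O4)c(O)c21 | target

**Step count**

Total step count: 11.
Longest linear sequence: 9 steps (steps 1–4, then 7–11). Steps 5 and 6 form the convergent branch.

**Steps most likely to fail**

Step 10.
- What may go wrong: acid-induced heterolysis of the benzylic C2–O1 bonds, with erosion of configuration or loss of the side chains by elimination. The reaction may also stall after the first closure, because the second acylation site sits next to the crowded axis, and trifluoroacetylation at C8 may compete.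
- Fallback: the same two-directional Friedel–Crafts closure is run on a substrate that has no benzylic ether, and ring B with its stereocentre is added afterwards under catalyst control. It sets out from 5 and comes back at 18.
- The disodium salt of 5 (NaH, DMF, 0 °C) opens β-propiolactone at the CH2–O carbon to give 3,3'-{[2,2',6,6'-tetrakis(benzyloxy)-[1,1'-biphenyl]-4,4'-diyl]bis(oxy)}dipropanoic acid F1.
- Trifluoroacetic anhydride in CH2Cl2 converts it through its bis(trifluoroacetic mixed anhydride) F2 into 5,5',7,7'-tetrakis(benzyloxy)-[6,6'-bichromane]-4,4'-dione F3.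
- Dehydrogenation with 2-iodoxybenzoic acid (DMSO, 80 °C) gives 5,5',7,7'-tetrakis(benzyloxy)-[6,6'-bichromene]-4,4'-dione F4.
- A double enantioselective conjugate addition of 4-(benzyloxy)phenylboronic acid, a reaction type known for chromones, should set C2 and C2'' as S and give (2S,2''S)-hexa-O-benzylsuccedaneaflavanone F5. Conditions: Pd(OCOCF3)2, (R)-4-tert-butyl-2-(pyridin-2-yl)-4,5-dihydrooxazole, NH4PF6, H2O, ClCH2CH2Cl, 60 °C. The ligand enantiomer is chosen by analogy with cyclic enones.
- F5 is hydrogenolysed under the conditions of step 11 to 18.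

Step 7.
- What may go wrong: elimination of the alkoxyphosphonium ion to the 1-arylbuta-1,3-diene, partial ionisation with erosion of the inversion, transfer of the carbonate group to the phenoxide, and stopping at the mono-ether.
- Fallback: the polarity is reversed so that the carbinol C–O bond is never broken. The (S)-alcohol is O-arylated with dibromide 4 in a copper-catalysed Ullmann-type etherification, which goes with retention. It sets out from 4, 6 and 8 and comes back at 11, so step 4 is then not needed.
- A carbonate would not survive Cs2CO3 at 110 °C, so 6 is silylated (TIPSCl, imidazole, DMF) to 4-(triisopropylsilyloxy)benzaldehyde F6.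
- Allylboration with 8 under (S)-TRIP, as in step 6, leads through the (S)-homoallyl pinacol borate F7 to (1S)-1-[4-(triisopropylsilyloxy)phenyl]but-3-en-1-ol F8.
- CuI, 3,4,7,8-tetramethyl-1,10-phenanthroline and Cs2CO3 in toluene at 110 °C join two molecules of F8 to 4 and give the (S,S)-bis(4-silyloxyphenyl homoallyl aryl ether) F9.
- Et3N·3HF in THF frees the (S,S)-bis(4-hydroxyphenyl homoallyl aryl ether) F10. No phenoxide is formed under these conditions, so loss of aryloxide through a quinone methide is avoided.
- CbzCl in pyridine at 0 °C gives 11.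

Step 3.
- What may go wrong: sluggish coupling at the doubly ortho-substituted carbon, protodeiodination, and onset of reaction at the C–Br bonds at the temperature needed, which would lead to oligomerisation.
- Fallback: oxidative instead of reductive coupling, at low temperature. It sets out from 3 and comes back at 4.
- Selective iodine–magnesium exchange (iPrMgCl·LiCl, THF, −20 °C, C–Br untouched) gives [2,6-bis(benzyloxy)-4-bromophenyl]magnesium chloride F11.
- F11 is homocoupled with 3,3',5,5'-tetra-tert-butyl-4,4'-diphenoquinone (−20 °C to rt), the known transition-metal-free oxidative homocoupling of aryl Grignard reagents, to give 4.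

**Further compounds**

F1 | step 10 | 3,3'-{[2,2',6,6'-tetrakis(benzyloxy)-[1,1'-biphenyl]-4,4'-diyl]bis(oxy)}dipropanoic acid | OC(=O)CCOc1cc(OCc2ccccc2)c(-c2c(OCc3ccccc3)cc(OCCC(=O)O)cc2OCc2ccccc2)c(OCc2ccccc2)c1
F2 | step 10 | bis(trifluoroacetic mixed anhydride) of F1 | FC(F)(F)C(=O)OC(=O)CCOc1cc(OCc2ccccc2)c(-c2c(OCc3ccccc3)cc(OCCC(=O)OC(=O)C(F)(F)F)cc2OCc2ccccc2)c(OCc2ccccc2)c1
F3 | step 10 | 5,5',7,7'-tetrakis(benzyloxy)-[6,6'-bichromane]-4,4'-dione | O=C1CCOc2cc(OCc3ccccc3)c(-c3c(OCc4ccccc4)cc4c(c3OCc3ccccc3)C(=O)CCO4)c(OCc3ccccc3)c21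
F4 | step 10 | 5,5',7,7'-tetrakis(benzyloxy)-[6,6'-bichromene]-4,4'-dione | O=c1ccoc2cc(OCc3ccccc3)c(-c3c(OCc4ccccc4)cc4occc(=O)c4c3OCc3ccccc3)c(OCc3ccccc3)c12
F5 | step 10 | (2S,2''S)-hexa-O-benzylsuccedaneaflavanone | O=C1C[C@@H](c2ccc(OCc3ccccc3)cc2)Oc2cc(OCc3ccccc3)c(-c3c(OCc4ccccc4)cc4c(c3OCc3ccccc3)C(=O)C[C@@H](c3ccc(OCc5ccccc5)cc3)O4)c(OCc3ccccc3)c21
F6 | step 7 | 4-(triisopropylsilyloxy)benzaldehyde | O=Cc1ccc(O[Si](C(C)C)(C(C)C)C(C)C)cc1
F7 | step 7 | (S)-homoallyl pinacol borate, the O-Bpin derivative of F8 | C=CC[C@H](OB1OC(C)(C)C(C)(C)O1)c1ccc(O[Si](C(C)C)(C(C)C)C(C)C)cc1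
F8 | step 7 | (1S)-1-[4-(triisopropylsilyloxy)phenyl]but-3-en-1-ol | C=CC[C@H](O)c1ccc(O[Si](C(C)C)(C(C)C)C(C)C)cc1
F9 | step 7 | (S,S)-bis(4-silyloxyphenyl homoallyl aryl ether) | C=CC[C@@H](c1ccc(O[Si](C(C)C)(C(C)C)C(C)C)cc1)Oc1cc(OCc2ccccc2)c(-c2c(OCc3ccccc3)cc(O[C@@H](CC=C)c3ccc(O[Si](C(C)C)(C(C)C)C(C)C)cc3)cc2OCc2ccccc2)c(OCc2ccccc2)c1
F10 | step 7 | (S,S)-bis(4-hydroxyphenyl homoallyl aryl ether) | C=CC[C@@H](c1ccc(O)cc1)Oc1cc(OCc2ccccc2)c(-c2c(OCc3ccccc3)cc(O[C@@H](CC=C)c3ccc(O)cc3)cc2OCc2ccccc2)c(OCc2ccccc2)c1
F11 | step 3 | [2,6-bis(benzyloxy)-4-bromophenyl]magnesium chloride | Cl[Mg]c1c(OCc2ccccc2)cc(Br)cc1OCc1ccccc1
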